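## The problem

Daucane numbering is used throughout. The cyclopentane is C1-C5 and is trans-fused along C1-C5 to the cycloheptene C1, C5-C10. C1 carries the angular methyl C15, C4 the tertiary hydroxyl and the isopropyl group, C6 the anisate, C8 the vinylic methyl C14, and C9 the free allylic hydroxyl.

C4, C5, C1 and C6 are contiguous stereocentres that include a quaternary carbon and a tertiary carbinol, and C9 is a fifth, remote one. C15, O4, O9 and H6 lie on the beta face. H5, the isopropyl group and O6 lie on the alpha face.

The hard relation is C1/C5/C4. The two groups on C1 that flank C5 (CH3 and C10H2) are almost equal in size. Closing the five-membered ring on a cycloheptenone enolate gives the cis fusion. The isopropyl group must end up cis to C10.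

C1 can still control everything if C5 stays trigonal while C4 is made. In a cyclohepta-1,3-diene C15 is axial and screens the beta face. Once C1 and C4 are fixed, C5 follows by equilibration.

The sensitive parts are the C4-C5-C6 aldol array (retro-aldol, E1cB loss of O4) and the doubly allylic C6-C7=C8-C9 unit (ionisation, allylic transposition).

The feature behind the key step is a hidden symmetry. Without C2-C4, the isopropyl group and O9, the atoms C1, C5-C10, C14, C15 and O6 form 3,6-dimethylcyclohepta-2,6-dienone. A twofold axis through C6=O and the midpoint of C9-C10 makes C1/C8, C5/C7, C10/C9 and C15/C14 pairwise equivalent.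

## Retrosynthesis

**C9-H, the ester C-O bond and C6-H (22 to 21, 19 + 20, 18).** The two carbinol hydrogens and the acyl group are removed first. The precursor is ene-dione 18, which has three stereocentres. The two ketones of 18 are not alike. Only C6 has the C4 hydroxyl next to it, so a hydroxyl-directed hydride can reduce C6 alone, from the hindered beta face. C9 is then reduced last from the open alpha face. Cutting the C-O bonds instead would require two separate stereocontrolled oxygenations.

**O9 (18 to 17).** C9 is the gamma carbon of the C6 enone, so its oxygen can come from an allylic oxidation of 17. This cut makes C9 and C10 both plain CH2 groups. The forward step must attack the ring CH2 and not the methyl C14.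

**C4-isopropyl bond (17 to 14 + 15).** The neighbouring cut, C4-C5 with the isopropyl group already in place, is Alternative 3 and should give the wrong diastereomer. Cutting C4-C11 instead leaves silyl dienol ether 14. In 14, C4 is the only carbonyl, C5 is trigonal and C1 is the only stereocentre. The nucleophile must come from the alpha face, and the unveiling must stop at the aldol stage.

**C4-C5 bond at the aldehyde level (14 to 13, 12, 10).** The enolised beta-diketone 13 comes from ketol 12. Ketol 12 comes from an aldol reaction between C5 and an aldehyde released from the butenyl chain of 10. The configurations at C4 and C5 in 12 do not matter because both centres are flattened again in 13. Only C5 is an sp3 alpha carbon of the C6 ketone, so no regiochemical question arises.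

**C1-C2 bond (10 to 7 + 8), the key cut.** Removing the butenyl chain leaves the achiral dienone 7, C9H12O. Cutting C1-C15 or C1-C10 would give unsymmetrical dienones with two competing acceptor sites. In 7 both sites are equivalent by symmetry. The enone that does not react is already C6=O/C7=C8(C14). The forward reaction must select one enone face and must add 1,4, once.

**C1-C5 and C7-C8 bonds, plus the furan oxygen (7 to 5, 4, 1 + 2).** Dienone 7 is the double beta-elimination product of oxygen-bridged ketone 5. Ketone 5 is the reduced (4+3) adduct of furan 1 and the oxyallyl cation 3 from ketone 2. The furan supplies C1, C10, C9, C8 and both methyl groups. The ketone supplies C5-C6-C7. The bridge oxygen serves twice as a leaving group.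

## Roads not taken

**Alternative 1:** cut C7=C8, the most obvious route. The forward key step is ring-closing metathesis of triene triol A1 with the second-generation Grubbs catalyst.
- A1 would be built on a cyclopentenone by conjugate addition at C1, aldol trapping at C5 and isopropyl addition at C4.
- The ring closure itself is safe, but it solves none of the stereochemistry.
- C5 must be set against a quaternary carbon whose CH3 and CH2 groups hardly differ.
- C6 and C9 must be set in freely rotating side chains.
- Three hydroxyl groups need protection and differentiation.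
- The chosen plan sets C6 and C9 on the finished ring and carries one silyl group for one step.

**Alternative 2:** cut C1-C5 and C1-C10, that is, delete C1. The six carbons C5-C10 then form a 2,5-dioxygenated toluene ring.
- The forward key step is an intramolecular Buchner ring expansion of diazo ketone A2 with Rh2(OAc)4 to give cycloheptatriene A3.
- The oxygen pattern of A3 is attractive, since two enol ethers sit at C6 and C9.
- The carbonyl that stabilises the diazo group ends up at C2 and costs about three steps to remove.
- The beta-silyloxy diazo ketone can divert through an oxonium ylide.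
- A2 needs an enantiopure hindered tertiary benzylic alcohol, which takes a long run-up.

**Alternative 3:** cut C4-C5 with the isopropyl ketone already in place. This means conjugate addition of a 4-methyl-3-oxopentyl unit to 7, giving diketone A4, followed by intramolecular aldol reaction.
- It is the shortest possible route.
- The new bond at C5 must form perpendicular to the enolate plane, from a chain that sits equatorial on C1, so the closure is cis.
- The chelated transition state puts O4 next to C6.
- The expected product is therefore ketol A5, with both C4 and C5 wrong.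
- Equilibration has no clear bias towards the trans ketol and competes with dehydration.
- The chosen plan spends three more steps to make C4 under the control of the axial methyl group.

Key step: step 4

Assumption: the sense of induction of the copper-carbene catalyst on 7 cannot be known in advance, so the ligand enantiomer is taken to be the one that gives (6R)-10.

## Steps

Step 1
Reactants: 1 2,5-dimethylfuran; 2 1,1,3-trichloropropan-2-one
Product: 4 2,4-dichloro-1,5-dimethyl-8-oxabicyclo[3.2.1]oct-6-en-3-one (epimers at the two CHCl centres), via dichloro-oxyallyl cation 3 (not isolated)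
Conditions: Et3N, CF3CH2OH, 0 °C to rt
Reagents that add atoms: none
Why: (4+3) cycloaddition of a furan and an oxyallyl cation formed by base-induced loss of HCl in a fluorinated alcohol; it closes the seven-membered carbocycle through the C1-C5 and C7-C8 bonds. The two methyl-bearing bridgeheads are necessarily cis across the oxygen bridge, and the CHCl centres are erased in step 2.

Step 2
Reactants: 4 2,4-dichloro-1,5-dimethyl-8-oxabicyclo[3.2.1]oct-6-en-3-one
Product: 5 1,5-dimethyl-8-oxabicyclo[3.2.1]octan-3-one (meso)
Conditions: H2 (1 atm), Pd/C, Et3N, MeOH, rt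
Reagents that add atoms: none
Why: Catalytic hydrogenolysis of the two activated C-Cl bonds alpha to the ketone and hydrogenation of the strained alkene run under the same conditions. The product is meso, so no stereochemical question arises.

Step 3
Reactants: 5 1,5-dimethyl-8-oxabicyclo[3.2.1]octan-3-one
Product: 7 3,6-dimethylcyclohepta-2,6-dien-1-one, via hydroxy enone 6 (not isolated)
Conditions: p-TsOH·H2O (cat.), toluene, reflux, Dean-Stark trap
Reagents that add atoms: none
Why: Acid-catalysed double beta-elimination: both tertiary C-O bonds of the bridge are beta to the ketone, so the ether opens to 6 and 6 loses water. The two conjugated trisubstituted alkenes are the most substituted arrangement available and should be the equilibrium product.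

Step 4
Reactants: 7 3,6-dimethylcyclohepta-2,6-dien-1-one; 8 but-3-en-1-ylmagnesium bromide
Product: 10 (6R)-6-(but-3-en-1-yl)-3,6-dimethylcyclohept-2-en-1-one, via magnesium dienolate 9 (not isolated)
Conditions: Cu(OTf)2 (3 mol %), 1-[(2S)-1-hydroxy-3,3-dimethylbutan-2-yl]-3-mesityl-4,5-dihydroimidazolium PF6 or its enantiomer (4 mol %), Et2O, -30 °C; then aq. NH4Cl
Reagents that add atoms: none
Why: Copper-catalysed asymmetric conjugate addition of a Grignard reagent to a beta-methyl cyclic enone, a reaction type established on six- and seven-membered 3-methylenones. The alkoxide-tethered N-heterocyclic carbene binds copper and magnesium, the butenylcuprate forms a pi complex with one enone, and addition at the beta carbon followed by reductive elimination gives the C1-C2 bond and dienolate 9. No ring is closed. The only new stereocentre, C1, is set by the chiral carbene ligand, which selects the enone face. Site selectivity is not an issue, because the twofold axis of 7 makes attack at C1 from one face identical to attack at C8 from the other, so both enones give the same enantiomer. The step needs 1,4- over 1,2-addition, which the carbene-copper catalyst secures, and a single addition, which is secured because 9 is an unreactive cross-conjugated dienolate until the quench. The untouched enone is already the C6 carbonyl and the C7=C8(C14) alkene of the target.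

Step 5
Reactants: 10 (6R)-6-(but-3-en-1-yl)-3,6-dimethylcyclohept-2-en-1-one
Product: 12 (8aS)-3-hydroxy-6,8a-dimethyl-2,3,3a,7,8,8a-hexahydroazulen-4(1H)-one (epimers at C3 and C3a), via keto aldehyde 11 (not isolated)
Conditions: O3, CH2Cl2/MeOH, -78 °C, stopped at consumption of 10; Me2S; then K2CO3, MeOH, 0 °C
Reagents that add atoms: ozone, [O-][O+]=O
Why: Ozone should cleave the electron-rich terminal alkene faster than the enone alkene. The intramolecular aldol addition (5-enolexo) of the only sp3 alpha carbon of the ketone, C5, to the aldehyde then closes the five-membered ring. The configurations at C4 and C5 are irrelevant because both centres become trigonal in step 6.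

Step 6
Reactants: 12 (8aS)-3-hydroxy-6,8a-dimethyl-2,3,3a,7,8,8a-hexahydroazulen-4(1H)-one
Product: 13 (8aS)-4-hydroxy-6,8a-dimethyl-1,7,8,8a-tetrahydroazulen-3(2H)-one (enol form of the 3,4-dione)
Conditions: Dess-Martin periodinane, CH2Cl2, 0 °C to rt
Reagents that add atoms: none
Why: Oxidation of a beta-hydroxy ketone to the beta-diketone under neutral conditions that avoid dehydration. The product should rest as the enol whose C5=C6 bond is exocyclic to the five-membered ring and linearly conjugated.

Step 7
Reactants: 13 (8aS)-4-hydroxy-6,8a-dimethyl-1,7,8,8a-tetrahydroazulen-3(2H)-one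
Product: 14 (8aS)-6,8a-dimethyl-4-[(triethylsilyl)oxy]-1,7,8,8a-tetrahydroazulen-3(2H)-one
Conditions: Et3SiCl, Et3N, DMAP (cat.), CH2Cl2, 0 °C
Reagents that add atoms: chlorotriethylsilane, CC[Si](Cl)(CC)CC
Why: O-silylation of the enolised beta-diketone. The isomer silylated at O6 keeps the double bond exocyclic to the cyclopentanone and has the longer O4=C4-C5=C6-C7=C8 conjugation, so it should be favoured. C4 is left as the only carbonyl group.

Step 8
Reactants: 14 (8aS)-6,8a-dimethyl-4-[(triethylsilyl)oxy]-1,7,8,8a-tetrahydroazulen-3(2H)-one; 15 isopropylmagnesium chloride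
Product: 17 (3R,3aR,8aS)-3-hydroxy-6,8a-dimethyl-3-(propan-2-yl)-2,3,3a,7,8,8a-hexahydroazulen-4(1H)-one, via silyl dienol carbinol 16 (not isolated)
Conditions: LaCl3·2LiCl, THF, -78 °C; AcOH; then Bu4NF/AcOH, THF, 0 °C; DBU (cat.), CH2Cl2, rt
Reagents that add atoms: none
Why: Lanthanide-promoted 1,2-addition of a Grignard reagent to a beta-silyloxy enone; in the cyclohepta-1,3-diene envelope of 14, C15 is axial and blocks the beta face, so the isopropyl group enters C4 from the alpha face and O4 becomes beta. Buffered fluoride frees the C6 enolate without the acid that would ionise the tertiary allylic alcohol, and protonation occurs at C5. Mild base should then settle C5 as the trans-fused epimer, in which C6 is cis to the small hydrogen-bonding hydroxyl group and trans to the isopropyl group.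

Step 9
Reactants: 17 (3R,3aR,8aS)-3-hydroxy-6,8a-dimethyl-3-(propan-2-yl)-2,3,3a,7,8,8a-hexahydroazulen-4(1H)-one
Product: 18 (3R,3aR,8aR)-3-hydroxy-6,8a-dimethyl-3-(propan-2-yl)-1,2,3,3a,8,8a-hexahydroazulene-4,7-dione
Conditions: Rh2(cap)4 (cap = caprolactamate, 1 mol %), 70% aq. t-BuOOH, ClCH2CH2Cl, 40 °C
Reagents that add atoms: tert-butyl hydroperoxide, CC(C)(C)OO
Why: Dirhodium-caprolactamate/hydroperoxide oxidation of an enone at its gamma position to the ene-dione, a known reaction type. The tert-butylperoxyl radical should abstract the secondary ring hydrogen at C9 in preference to a primary hydrogen of C14, and base-free conditions spare the aldol unit.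

Step 10
Reactants: 18 (3R,3aR,8aR)-3-hydroxy-6,8a-dimethyl-3-(propan-2-yl)-1,2,3,3a,8,8a-hexahydroazulene-4,7-dione
Product: 19 (3R,3aS,4S,8aR)-3,4-dihydroxy-6,8a-dimethyl-3-(propan-2-yl)-2,3,3a,4,8,8a-hexahydroazulen-7(1H)-one
Conditions: Me4NBH(OAc)3, MeCN/AcOH, -30 °C
Reagents that add atoms: none
Why: Hydroxyl-directed Evans-Saksena reduction: O4 displaces an acetate on boron, and the tethered hydride reaches C6 from the beta face on which O4 stands, giving the 6-alpha alcohol. The C9 carbonyl has no neighbouring hydroxyl group and should not react with this weak hydride.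

Step 11
Reactants: 19 (3R,3aS,4S,8aR)-3,4-dihydroxy-6,8a-dimethyl-3-(propan-2-yl)-2,3,3a,4,8,8a-hexahydroazulen-7(1H)-one; 20 4-methoxybenzoyl chloride
Product: 21 (3R,3aS,4S,8aR)-3-hydroxy-6,8a-dimethyl-7-oxo-3-(propan-2-yl)-1,2,3,3a,4,7,8,8a-octahydroazulen-4-yl 4-methoxybenzoate
Conditions: Et3N, DMAP, CH2Cl2, 0 °C to rt
Reagents that add atoms: none
Why: DMAP-catalysed acylation. The secondary C6 hydroxyl group reacts while the tertiary C4 hydroxyl group is too hindered, so no protection is needed.

Step 12
Reactants: 21 (3R,3aS,4S,8aR)-3-hydroxy-6,8a-dimethyl-7-oxo-3-(propan-2-yl)-1,2,3,3a,4,7,8,8a-octahydroazulen-4-yl 4-methoxybenzoate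
Product: 22 (3R,3aS,4S,7R,8aR)-3,7-dihydroxy-6,8a-dimethyl-3-(propan-2-yl)-1,2,3,3a,4,7,8,8a-octahydroazulen-4-yl 4-methoxybenzoate
Conditions: NaBH4, CeCl3·7H2O, MeOH, -78 °C
Reagents that add atoms: none
Why: Luche 1,2-reduction of the enone, which leaves the ester untouched. The axial C15 on C1 is 1,3-related to C9 and screens the beta face, so hydride should arrive from the alpha face and give the 9-beta alcohol.

## Compound list

1 | 2,5-dimethylfuran | Cc1ccc(C)o1 | starting material
2 | 1,1,3-trichloropropan-2-one | ClCC(=O)C(Cl)Cl | starting material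
3 | 1,3-dichloro-2-oxidoallyl cation | [O-]C(=CCl)[CH+]Cl | intermediate
4 | 2,4-dichloro-1,5-dimethyl-8-oxabicyclo[3.2.1]oct-6-en-3-one (epimers at the CHCl centres) | O1[C@]2(C)C=C[C@@]1(C)C(Cl)C(=O)C2Cl | intermediate
5 | 1,5-dimethyl-8-oxabicyclo[3.2.1]octan-3-one (meso) | O1[C@]2(C)CC[C@@]1(C)CC(=O)C2 | intermediate
6 | 6-hydroxy-3,6-dimethylcyclohept-2-en-1-one (racemic) | CC1=CC(=O)CC(C)(O)CC1 | intermediate
7 | 3,6-dimethylcyclohepta-2,6-dien-1-one | CC1=CC(=O)C=C(C)CC1 | intermediate
8 | but-3-en-1-ylmagnesium bromide | C=CCC[Mg]Br | starting material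
9 | bromomagnesium dienolate of 10 | C=CCC[C@]1(C)CCC(C)=CC(=C1)O[Mg]Br | intermediate
10 | (6R)-6-(but-3-en-1-yl)-3,6-dimethylcyclohept-2-en-1-one | C=CCC[C@]1(C)CCC(C)=CC(=O)C1 | intermediate
11 | 3-[(1S)-1,4-dimethyl-6-oxocyclohept-4-en-1-yl]propanal | O=CCC[C@]1(C)CCC(C)=CC(=O)C1 | intermediate
12 | (8aS)-3-hydroxy-6,8a-dimethyl-2,3,3a,7,8,8a-hexahydroazulen-4(1H)-one (epimers at C3, C3a) | O=C1C=C(C)CC[C@@]2(C)CCC(O)C12 | intermediate
13 | (8aS)-4-hydroxy-6,8a-dimethyl-1,7,8,8a-tetrahydroazulen-3(2H)-one | OC1=C2C(=O)CC[C@]2(C)CCC(C)=C1 | intermediate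
14 | (8aS)-6,8a-dimethyl-4-[(triethylsilyl)oxy]-1,7,8,8a-tetrahydroazulen-3(2H)-one | CC[Si](CC)(CC)OC1=C2C(=O)CC[C@]2(C)CCC(C)=C1 | intermediate
15 | isopropylmagnesium chloride | CC(C)[Mg]Cl | starting material
16 | (3R,8aS)-6,8a-dimethyl-3-(propan-2-yl)-4-[(triethylsilyl)oxy]-1,2,3,7,8,8a-hexahydroazulen-3-ol | CC[Si](CC)(CC)OC1=C2[C@](O)(C(C)C)CC[C@]2(C)CCC(C)=C1 | intermediate
17 | (3R,3aR,8aS)-3-hydroxy-6,8a-dimethyl-3-(propan-2-yl)-2,3,3a,7,8,8a-hexahydroazulen-4(1H)-one | O=C1C=C(C)CC[C@@]2(C)CC[C@@](O)(C(C)C)[C@H]12 | intermediate
18 | (3R,3aR,8aR)-3-hydroxy-6,8a-dimethyl-3-(propan-2-yl)-1,2,3,3a,8,8a-hexahydroazulene-4,7-dione | O=C1C=C(C)C(=O)C[C@@]2(C)CC[C@@](O)(C(C)C)[C@H]12 | intermediate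
19 | (3R,3aS,4S,8aR)-3,4-dihydroxy-6,8a-dimethyl-3-(propan-2-yl)-2,3,3a,4,8,8a-hexahydroazulen-7(1H)-one | O[C@H]1C=C(C)C(=O)C[C@@]2(C)CC[C@@](O)(C(C)C)[C@H]12 | intermediate
20 | 4-methoxybenzoyl chloride | COc1ccc(cc1)C(Cl)=O | starting material
21 | (3R,3aS,4S,8aR)-3-hydroxy-6,8a-dimethyl-7-oxo-3-(propan-2-yl)-1,2,3,3a,4,7,8,8a-octahydroazulen-4-yl 4-methoxybenzoate | COc1ccc(C(=O)O[C@H]2C=C(C)C(=O)C[C@@]3(C)CC[C@@](O)(C(C)C)[C@H]23)cc1 | intermediate
22 | (3R,3aS,4S,7R,8aR)-3,7-dihydroxy-6,8a-dimethyl-3-(propan-2-yl)-1,2,3,3a,4,7,8,8a-octahydroazulen-4-yl 4-methoxybenzoate | COc1ccc(C(=O)O[C@H]2C=C(C)[C@H](O)C[C@@]3(C)CC[C@@](O)(C(C)C)[C@H]23)cc1 | target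

## Step count and least certain steps

Total step count: 12. Longest linear sequence: 12 steps, from 1 and 2. Compounds 8, 15 and 20 are bought.

**Step 4 (key step).**
- Risk: face discrimination on a flat, cross-conjugated seven-membered dienone may be poor, and direct 1,2-addition of the Grignard reagent may compete, because the acceptor carbon is fully substituted.
- Fallback: resolution instead of catalysis, setting out from 7 and returning at 10. Compound 7 is treated with 8, CuBr·SMe2 and Me3SiCl to give racemic 6-(but-3-en-1-yl)-3,6-dimethylcyclohept-2-en-1-one F1. Lithiated (S)-N,S-dimethyl-S-phenylsulfoximine is added to its carbonyl group, and the diastereomeric adducts are separated. The beta-hydroxysulfoximine of the (6R) ketone F2 is heated in toluene, which releases 10.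

**Step 3.**
- Risk: the eliminations may stop halfway or run towards exocyclic or deconjugated alkenes, and prolonged acid may move the double bonds into a linear dienone.
- Fallback: anionic opening followed by a separate, non-equilibrating dehydration, setting out from 5 and returning at 7. LDA in THF opens the bridge by E1cB elimination to 6, which is isolated. Compound 6 is then dehydrated with the Burgess reagent in warm toluene.

**Step 5.**
- Risk: ozone may also attack the enone alkene, and the ketol may dehydrate under the basic conditions, which would lose the C4 oxygen.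
- Fallback: the aldehyde is carried in masked form instead of being made by oxidation, setting out from 7 and returning at 12. Step 4 is run with [2-(1,3-dioxan-2-yl)ethyl]magnesium bromide to give (6S)-6-[2-(1,3-dioxan-2-yl)ethyl]-3,6-dimethylcyclohept-2-en-1-one F3. Aqueous HCl in THF releases 11, and K2CO3 in MeOH closes it to 12.

**Step 8.**
- Risk: the branched Grignard reagent may enolise 14 or reduce it by beta-hydride transfer. The tertiary, doubly allylic alcohol may also ionise during unveiling and dehydrate to the cross-conjugated dienone.
- Fallback: a smaller sp2 nucleophile without beta-hydrogen, then saturation, setting out from 14 and returning at 17. Isopropenylmagnesium bromide with LaCl3·2LiCl, followed by the same buffered fluoride treatment, gives (3S,3aR,8aS)-3-hydroxy-6,8a-dimethyl-3-(prop-1-en-2-yl)-2,3,3a,7,8,8a-hexahydroazulen-4(1H)-one F4. Its 1,1-disubstituted alkene is hydrogenated over RhCl(PPh3)3 in benzene, which leaves the trisubstituted enone untouched.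

**Step 9.**
- Risk: hydrogen abstraction may occur at C14 as well as at C9, and the warm aqueous medium may start retro-aldol cleavage.
- Fallback: polar gamma-oxygenation instead of radical oxidation, setting out from 17 and returning at 18. Me3SiOTf and Et3N give the bis(trimethylsilyl) derivative with the C6,C8-dienol ether F5. Buffered mCPBA oxidises its terminal C8=C9 bond, and after work-up the 9-hydroxy enone F6 is obtained. MnO2 oxidises F6 to 18.

**Step 12.**
- Risk: facial selectivity may be insufficient if the alpha-oriented anisate at C6 shields the alpha face as much as C15 shields the beta face.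
- Fallback: inversion instead of direct delivery, setting out from 21 and returning at 22. The reduction product with the 9-alpha hydroxyl group F7 is subjected to a Mitsunobu reaction with 4-nitrobenzoic acid, PPh3 and DIAD. This gives the 9-beta 4-nitrobenzoate F8. The more electrophilic nitrobenzoate is then removed selectively with K2CO3 in MeOH at 0 °C.

## Further compounds

F1 | step 4 | racemic 6-(but-3-en-1-yl)-3,6-dimethylcyclohept-2-en-1-one | C=CCCC1(C)CCC(C)=CC(=O)C1
F2 | step 4 | beta-hydroxysulfoximine from (6R)-10 and (S)-N,S-dimethyl-S-phenylsulfoximine (carbinol centre as formed) | C=CCC[C@]1(C)CCC(C)=CC(O)(C[S@@](=O)(=NC)c2ccccc2)C1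
F0 | step 3 | none | none
F3 | step 5 | (6S)-6-[2-(1,3-dioxan-2-yl)ethyl]-3,6-dimethylcyclohept-2-en-1-one | C1COC(CC[C@]2(C)CCC(C)=CC(=O)C2)OC1
F4 | step 8 | (3S,3aR,8aS)-3-hydroxy-6,8a-dimethyl-3-(prop-1-en-2-yl)-2,3,3a,7,8,8a-hexahydroazulen-4(1H)-one | O=C1C=C(C)CC[C@@]2(C)CC[C@@](O)(C(C)=C)[C@H]12
F5 | step 9 | bis(trimethylsilyl) derivative of 17 (O4 silyl ether, C6,C8-dienol silyl ether) | C[Si](C)(C)OC1=CC(C)=CC[C@@]2(C)CC[C@@](O[Si](C)(C)C)(C(C)C)[C@H]12
F6 | step 9 | 9-hydroxy derivative of 17 (epimers at C9) | O=C1C=C(C)C(O)C[C@@]2(C)CC[C@@](O)(C(C)C)[C@H]12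
F7 | step 12 | 9-epimer of 22 (9-alpha hydroxyl) | COc1ccc(C(=O)O[C@H]2C=C(C)[C@@H](O)C[C@@]3(C)CC[C@@](O)(C(C)C)[C@H]23)cc1
F8 | step 12 | 9-beta 4-nitrobenzoate of 22 | COc1ccc(C(=O)O[C@H]2C=C(C)[C@H](OC(=O)c4ccc(cc4)[N+](=O)[O-])C[C@@]3(C)CC[C@@](O)(C(C)C)[C@H]23)cc1
A1 | alternative 1 | triene triol opened at C7=C8 (C6 vinyl carbinol and C9 isopropenyl carbinol on the complete cyclopentane) | C=C[C@H](O)[C@H]1[C@](O)(C(C)C)CC[C@]1(C)C[C@@H](O)C(C)=C
A2 | alternative 2 | 2-diazo-5-(2,5-dimethoxy-4-methylphenyl)-6-methyl-5-[(triethylsilyl)oxy]heptan-3-one | CC(=[N+]=[N-])C(=O)C[C@@](O[Si](CC)(CC)CC)(C(C)C)c1cc(OC)c(C)cc1OC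
A3 | alternative 2 | ring-expanded cycloheptatriene (C2 ketone, enol ethers at C6 and C9) | COC1=C[C@@]2(C)C(=O)C[C@@](O[Si](CC)(CC)CC)(C(C)C)C2=C(OC)C=C1C
A4 | alternative 3 | 3,6-dimethyl-6-(4-methyl-3-oxopentyl)cyclohept-2-en-1-one, C1 configured as in 10 | CC(C)C(=O)CC[C@]1(C)CCC(C)=CC(=O)C1
A5 | alternative 3 | cis-fused ketol, epimer of 17 at both C4 and C5 | O=C1C=C(C)CC[C@@]2(C)CC[C@](O)(C(C)C)[C@@H]12
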